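Readings and results are simulated with made-up constants, noise included.

How much starting complex, complex with one exchanged and incoming ligand stand in the flask at 25 min?

all flasks: starting complex 0.20 M
- dawn: incoming ligand 0.17 M; run made earlier
- noon: incoming ligand 0.39 M; run made earlier
- flask: incoming ligand 0.260 M; time 25 min

| run | time / min | complex with one exchanged / % | starting complex / % |
|---|---|---|---|
| dawn | 4.00 | 23 | 80 |
| dawn | 8.00 | 26 | 69 |
| dawn | 12.0 | 35 | 63 |
| dawn | 15.0 | 42 | 56 |
| dawn | 20.0 | 46 | 52 |
| dawn | 25.0 | 50 | 50 |
| dawn | 30.0 | 49 | 47 |
| noon | 1.50 | 17 | 81 |
| noon | 5.00 | 40 | 56 |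
| noon | 8.00 | 54 | 48 |
| noon | 12.0 | 65 | 42 |
| noon | 20.0 | 68 | 32 |
| noon | 25.0 | 76 | 26 |
| noon | 30.0 | 73 | 22 |

(standard deviation of a reading: 2 percentage points)

- the numbers in the tables scatter with a standard deviation of 2 percentage points
- candidate steps: 2 incoming ligand -> self-condensation product; complex with one exchanged + incoming ligand -> leaving ligand + complex with two exchanged; complex with one exchanged -> over-reaction product; starting complex + incoming ligand -> leaving ligand + complex with one exchanged

* concentration of complex with one exchanged at 25 min, in M
* concentration of starting complex at 25 min, in M
* concentration of incoming ligand at 25 min, in M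

At each moment the starting complex, [M], decays pseudo-first-order in the standing incoming ligand, [X]: d ln[M]/dt = −k[X], with k the exchange constant. Integrated in closed form, this gives the exposure, S = ln([M] charged/[M] left) = k∫[X]dt, read at 25.0 min as 0.693 in the dawn run and 1.35 in the noon run.

Per molar of incoming ligand charged, S falls from 4.08 L mol⁻¹ to 3.45 L mol⁻¹, so the reckoning here assumes that S bends downward with that charge, at fixed time and fixed charge of starting complex. The line from zero through the dawn run, continued to 0.260 M, then lies above the curve: on that assumption, and within the scatter of the readings, the upper bound on S is 1.06, and the lower bound on [M] is 0.0693 M. The chord from dawn to noon lies below it: on the same terms the lower bound on S is 0.961, and the upper bound on [M] is 0.0765 M.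

The forecast, holding of the incoming ligand that “the loss looks second-order”, gives 0.08 M of starting complex, 0.119 M of complex with one exchanged and 0.04 M of incoming ligand. Its [M] stands above the bracket by 1.7 percentage points of the charge, less than the scatter of one reading, 2 points.

The flask gives 0.0749 M of starting complex, 0.122 M of complex with one exchanged and 0.0385 M of incoming ligand, each within the forecast's range.

    2 incoming ligand → self-condensation product (k = 0.00260 L mol⁻¹ s⁻¹)
    complex with one exchanged + incoming ligand → leaving ligand + complex with two exchanged (k = 2.80 × 10⁻⁴ L mol⁻¹ s⁻¹)
    complex with one exchanged → over-reaction product (k = 6.50 × 10⁻⁷ s⁻¹)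
    starting complex + incoming ligand → leaving ligand + complex with one exchanged (k = 0.00690 L mol⁻¹ s⁻¹)

The exposure of this flask is 0.983, inside the bracket. Over-reaction makes no difference in this flask: its half-life, 300 h, is long against 25 min. For the neighbouring flask with 0.44 M of incoming ligand, the dawn-noon chord continued gives S of 1.50, so about 0.0448 M of starting complex at 25.0 min. That neighbouring flask computes to 0.0454 M.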